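**Plan**
Retrosynthesis: (1) cut the cyclopentane bond between the carbinol carbon C1 and the ring-fusion carbon C8a of the hydroazulene (reductive ketyl–enone cyclization); (2) cut the bond between the tetrasubstituted alkene carbon C5 and the ethylene bridge (Stork–Danheiser addition/transposition); (3) cut the oxepane C2–O and cyclohexane C5a–C6 bonds of the benzoxepine (diepoxide cascade).
Forward: geranyl bromide → acyclic diepoxy enol silane → trans-fused oxepane/cyclohexanone in one cascade → tertiary carbinol → iodide. Cycloheptane-1,3-dione → chiral dienyl vinylogous ester. Fragment union gives the cross-conjugated cycloheptadienone, the cyclopentane is closed on it, then reduction and desilylation.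
Enabling feature: in the hydroazulene, C1(OH)Me and C7(OH) are 1,4-related through C8a–C8. At the ketone level C7=O/C8=C8a is an enone whose β-carbon is the ring-fusion carbon, and C1 is a ketyl carbon held three atoms from C3a, so the five-membered ring closes 5-exo.
Stereochemistry: Shi epoxidation sets C3, C5a, C9a (and C6 through the chair); equatorial MeLi addition sets C7 of the benzoxepine; Cu-catalysed conjugate addition sets C3a; the key step sets C8a and C1 from C3a; CBS reduction sets C7 of the azulene.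

Key step: step 16

Remark: the D-fructose-derived Shi ketone is taken to give R,R-epoxides from E-trisubstituted alkenes, and the ligand antipode in step 12 is the one that gives 6S; locants follow the benzoxepine (left half) and azulene (right half) numbering of the target name.

Step 1
Reactants: 1 dimethyl (2-oxopropyl)phosphonate; 2 geranyl bromide
Product: 3 dimethyl [(5E)-6,10-dimethyl-2-oxoundeca-5,9-dien-1-yl]phosphonate
Conditions: NaH, THF, 0 °C; n-BuLi, 0 °C; then 2, 0 °C to rt; aq. NH4Cl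
Reagents that add atoms: none
Why: The β-keto phosphonate dianion reacts at its more basic terminal carbon with the allylic bromide (SN2 γ-alkylation of a dianion), so the phosphonate stays in place for the olefination and both alkenes are untouched.

Step 2
Reactants: 3 dimethyl [(5E)-6,10-dimethyl-2-oxoundeca-5,9-dien-1-yl]phosphonate; 4 (benzyloxy)acetaldehyde
Product: 5 (2E,7E)-1-(benzyloxy)-8,12-dimethyltrideca-2,7,11-trien-4-one
Conditions: LiCl, DBU, MeCN, rt
Reagents that add atoms: none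
Why: Masamune–Roush Horner–Wadsworth–Emmons olefination of the stabilized phosphonate should give the E enone under base mild enough for the γ-alkoxy enone.

Step 3
Reactants: 5 (2E,7E)-1-(benzyloxy)-8,12-dimethyltrideca-2,7,11-trien-4-one
Product: 6 (4E)-6-(benzyloxy)-1-[(2R,3R)-3-{2-[(2R)-3,3-dimethyloxiran-2-yl]ethyl}-3-methyloxiran-2-yl]hex-4-en-3-one
Conditions: D-fructose-derived Shi ketone (30 mol %), Oxone, K2CO3, Bu4NHSO4, MeCN/DMM/aq. borate–EDTA buffer, 0 °C
Reagents that add atoms: potassium peroxymonosulfate (Oxone), [K+].[O-]S(=O)(=O)OO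
Why: Shi asymmetric epoxidation: the chiral dioxirane oxidizes only the two electron-rich trisubstituted alkenes, each from the face that leads to the R,R and R epoxides (catalyst control), and leaves the electron-poor enone alkene.

Step 4
Reactants: 6 (4E)-6-(benzyloxy)-1-[(2R,3R)-3-{2-[(2R)-3,3-dimethyloxiran-2-yl]ethyl}-3-methyloxiran-2-yl]hex-4-en-3-one
Product: 8 {[(3Z)-6-(benzyloxy)-1-[(2R,3R)-3-{2-[(2R)-3,3-dimethyloxiran-2-yl]ethyl}-3-methyloxiran-2-yl]hex-3-en-3-yl]oxy}(tert-butyl)dimethylsilane, via lithium enolate 7 (not isolated)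
Conditions: L-Selectride, THF, −78 °C; then TBSCl, HMPA, −78 to 0 °C
Reagents that add atoms: tert-butyldimethylsilyl chloride, CC(C)(C)[Si](C)(C)Cl
Why: L-Selectride adds hydride to the β-carbon of the s-cis enone (conjugate reduction) to give the Z lithium enolate regiospecifically, and TBSCl/HMPA silylates it on oxygen without the Lewis acidity that would open the epoxides.

Step 5
Reactants: 8 {[(3Z)-6-(benzyloxy)-1-[(2R,3R)-3-{2-[(2R)-3,3-dimethyloxiran-2-yl]ethyl}-3-methyloxiran-2-yl]hex-3-en-3-yl]oxy}(tert-butyl)dimethylsilane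
Product: 9 (3R,5aR,6R,9aR)-6-[2-(benzyloxy)ethyl]-3-[(tert-butyldimethylsilyl)oxy]-2,2,5a-trimethyloctahydro-1-benzoxepin-7(2H)-one
Conditions: TBSOTf (0.3 equiv), 2,6-di-tert-butyl-4-methylpyridine, CH2Cl2, −78 °C
Reagents that add atoms: none
Why: Tandem oxa-/carbacyclization of a diepoxide with enol silane termination: the silyl triflate activates the terminal epoxide, the internal epoxide oxygen opens it at the tertiary carbon (7-endo), and the resulting epoxonium ion is opened with inversion at its tertiary carbon by the enol silane through a chair, which gives the trans ring fusion, carries C3, C5a and C9a over from the epoxides, places the C6 chain equatorial from the Z enol ether geometry, and releases TBSOTf to carry the chain.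

Step 6
Reactants: 9 (3R,5aR,6R,9aR)-6-[2-(benzyloxy)ethyl]-3-[(tert-butyldimethylsilyl)oxy]-2,2,5a-trimethyloctahydro-1-benzoxepin-7(2H)-one
Product: 11 (3R,5aR,6R,7S,9aR)-6-[2-(benzyloxy)ethyl]-3,7-bis[(tert-butyldimethylsilyl)oxy]-2,2,5a,7-tetramethyldecahydro-1-benzoxepine, via lithium alkoxide 10 (not isolated)
Conditions: MeLi, Et2O/THF, −78 °C; then TBSOTf, −78 to 0 °C
Reagents that add atoms: methyllithium, [Li]C; tert-butyldimethylsilyl trifluoromethanesulfonate, CC(C)(C)[Si](C)(C)OS(=O)(=O)C(F)(F)F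
Why: 1,2-Addition of methyllithium to the ketone from the equatorial direction, because the axial approach is blocked by the syn-axial angular methyl group, should give the axial tertiary alkoxide (7S), which is silylated in the same flask by the reactive silyl triflate.

Step 7
Reactants: 11 (3R,5aR,6R,7S,9aR)-6-[2-(benzyloxy)ethyl]-3,7-bis[(tert-butyldimethylsilyl)oxy]-2,2,5a,7-tetramethyldecahydro-1-benzoxepine
Product: 12 2-[(3R,5aR,6R,7S,9aR)-3,7-bis[(tert-butyldimethylsilyl)oxy]-2,2,5a,7-tetramethyldecahydro-1-benzoxepin-6-yl]ethan-1-ol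
Conditions: H2 (1 atm), Pd/C, EtOAc, rt
Reagents that add atoms: none
Why: Hydrogenolysis of the benzyl ether over palladium in a neutral aprotic solvent leaves the silyl ethers and the oxepane untouched.

Step 8
Reactants: 12 2-[(3R,5aR,6R,7S,9aR)-3,7-bis[(tert-butyldimethylsilyl)oxy]-2,2,5a,7-tetramethyldecahydro-1-benzoxepin-6-yl]ethan-1-ol
Product: 13 (3R,5aR,6R,7S,9aR)-3,7-bis[(tert-butyldimethylsilyl)oxy]-6-(2-iodoethyl)-2,2,5a,7-tetramethyldecahydro-1-benzoxepine
Conditions: I2, PPh3, imidazole, CH2Cl2, 0 °C to rt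
Reagents that add atoms: iodine, II
Why: Appel-type iodination converts the primary alcohol to the iodide by SN2 displacement of the oxyphosphonium ion under buffered conditions that spare both silyl ethers.

Step 9
Reactants: 14 cycloheptane-1,3-dione
Product: 15 2-methylcycloheptane-1,3-dione
Conditions: MeI, K2CO3, acetone, reflux
Reagents that add atoms: iodomethane, CI
Why: C-Alkylation of the 1,3-diketone enolate at the carbon between the carbonyl groups, favoured because cycloheptane-1,3-dione is little enolized and reacts through carbon.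

Step 10
Reactants: 15 2-methylcycloheptane-1,3-dione
Product: 16 3-ethoxy-2-methylcyclohept-2-en-1-one
Conditions: EtOH, p-TsOH (cat.), toluene, reflux (Dean–Stark)
Reagents that add atoms: ethanol, CCO
Why: Acid-catalysed enol etherification of the symmetrical 1,3-diketone with azeotropic removal of water gives a single vinylogous ester.

Step 11
Reactants: 16 3-ethoxy-2-methylcyclohept-2-en-1-one
Product: 18 3-ethoxy-2-methylcyclohepta-2,6-dien-1-one, via silyl dienol ether 17 (not isolated)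
Conditions: LDA, THF, −78 °C; TMSCl; then Pd(OAc)2, MeCN, rt
Reagents that add atoms: none
Why: Kinetic deprotonation of the vinylogous ester at the α′ carbon, O-silylation and Saegusa–Ito oxidation (palladation of the silyl enol ether, β-hydride elimination) introduce the α′,β′ double bond and give the cross-conjugated dienone.

Step 12
Reactants: 18 3-ethoxy-2-methylcyclohepta-2,6-dien-1-one; 19 2-(2-bromoethyl)-2-methyl-1,3-dioxolane
Product: 22 (6S)-3-ethoxy-2,7-dimethyl-6-[2-(2-methyl-1,3-dioxolan-2-yl)ethyl]cyclohept-2-en-1-one (C7 epimers), via Grignard reagent 20 (not isolated), via magnesium enolate 21 (not isolated)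
Conditions: 19, Mg, THF, rt; then CuBr·SMe2 (5 mol %), Josiphos-type diphosphine (6 mol %), t-BuOMe, −78 °C, slow addition of 18; then MeI, DMPU, −30 °C to rt
Reagents that add atoms: iodomethane, CI
Why: Copper-catalysed asymmetric conjugate addition of the Grignard reagent to the unsubstituted enone arm (the vinylogous ester arm is inert) sets C6, the future ring-fusion carbon, under control of the chiral ligand, and the magnesium enolate is then C-methylated at C7.

Step 13
Reactants: 22 (6S)-3-ethoxy-2,7-dimethyl-6-[2-(2-methyl-1,3-dioxolan-2-yl)ethyl]cyclohept-2-en-1-one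
Product: 23 (6S)-3-ethoxy-2,7,7-trimethyl-6-[2-(2-methyl-1,3-dioxolan-2-yl)ethyl]cyclohept-2-en-1-one
Conditions: LDA, THF, −78 °C; MeI, −78 to 0 °C
Reagents that add atoms: iodomethane, CI
Why: Stork–Danheiser-type α′-alkylation: LDA removes the remaining α′ proton kinetically and the enolate is methylated, which gives the gem-dimethyl group and removes the C7 stereocentre.

Step 14
Reactants: 23 (6S)-3-ethoxy-2,7,7-trimethyl-6-[2-(2-methyl-1,3-dioxolan-2-yl)ethyl]cyclohept-2-en-1-one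
Product: 25 (6R)-3-ethoxy-2,7,7-trimethyl-6-[2-(2-methyl-1,3-dioxolan-2-yl)ethyl]cyclohepta-2,4-dien-1-one, via silyl dienol ether 24 (not isolated)
Conditions: LDA, THF, −78 °C; TMSCl; then Pd(OAc)2, MeCN, rt
Reagents that add atoms: none
Why: With no α′ proton left, LDA deprotonates the γ carbon to the extended enolate, which is silylated on oxygen, and Saegusa–Ito oxidation of this silyl dienol ether (palladation at C4, β-hydride elimination from C5) gives the 2,4-dienone.

Step 15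
Reactants: 13 (3R,5aR,6R,7S,9aR)-3,7-bis[(tert-butyldimethylsilyl)oxy]-6-(2-iodoethyl)-2,2,5a,7-tetramethyldecahydro-1-benzoxepine; 25 (6R)-3-ethoxy-2,7,7-trimethyl-6-[2-(2-methyl-1,3-dioxolan-2-yl)ethyl]cyclohepta-2,4-dien-1-one
Product: 28 (5R)-3-{2-[(3R,5aR,6R,7S,9aR)-3,7-bis[(tert-butyldimethylsilyl)oxy]-2,2,5a,7-tetramethyldecahydro-1-benzoxepin-6-yl]ethyl}-2,4,4-trimethyl-5-(3-oxobutyl)cyclohepta-2,6-dien-1-one, via alkyllithium 26 (not isolated), via lithium alkoxide adduct 27 (not isolated)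
Conditions: 13, t-BuLi (2.1 equiv), Et2O, −78 °C; add 25, −78 to 0 °C; aq. NH4Cl; then PPTS, acetone/H2O, 50 °C
Reagents that add atoms: water, O
Why: Iodine–lithium exchange gives the primary alkyllithium, which adds 1,2 to the hindered vinylogous ester carbonyl (no α′ proton to enolize), and mild acid then effects the Stork–Danheiser transposition (loss of the tertiary hydroxyl, hydrolysis of the ethoxy-stabilized pentadienyl cation at C3) and hydrolyses the dioxolane, giving the cross-conjugated dienone with the tetrasubstituted alkene while the TBS ethers survive.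

Step 16
Reactants: 28 (5R)-3-{2-[(3R,5aR,6R,7S,9aR)-3,7-bis[(tert-butyldimethylsilyl)oxy]-2,2,5a,7-tetramethyldecahydro-1-benzoxepin-6-yl]ethyl}-2,4,4-trimethyl-5-(3-oxobutyl)cyclohepta-2,6-dien-1-one
Product: 29 (1R,3aR,8aR)-5-{2-[(3R,5aR,6R,7S,9aR)-3,7-bis[(tert-butyldimethylsilyl)oxy]-2,2,5a,7-tetramethyldecahydro-1-benzoxepin-6-yl]ethyl}-1-hydroxy-1,4,4,6-tetramethyl-2,3,3a,4,8,8a-hexahydroazulen-7(1H)-one
Conditions: SmI2 (2.5 equiv), HMPA, t-BuOH (2 equiv), THF, −78 °C
Reagents that add atoms: none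
Why: SmI2 transfers one electron to give a samarium(III) ketyl of the methyl ketone (or the equivalent dienone radical anion), the carbinol carbon bonds to the β-carbon of the disubstituted enone arm to form C1–C8a, and a second electron transfer with protonation at C8 by t-BuOH returns the tetrasubstituted enone. The closest known reaction type is the SmI2-mediated ketyl–olefin (ketone–enone) reductive cyclization. The cyclopentane closes in the 5-exo-trig mode; attack on the other β-carbon (C5) would be a 6-exo closure onto a fully substituted alkene carbon beside the quaternary centre and should not compete. C8a is controlled by C3a, because the three-atom tether reaches only the alkene face on which it stands, which gives the cis ring fusion; C1 is controlled by the preference of the bulky HMPA-solvated O–Sm group to lie anti to the enone C=C, which places the hydroxyl trans to C8 and the methyl cis to it as in the target. The step needs cyclization to outrun simple reduction or pinacol coupling of the dienone, which is secured by the fast 5-exo closure, by HMPA (which also suppresses Sm chelation between the ketyl and enone oxygens that would invert C1) and by a limited amount of SmI2 at −78 °C.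

Step 17
Reactants: 29 (1R,3aR,8aR)-5-{2-[(3R,5aR,6R,7S,9aR)-3,7-bis[(tert-butyldimethylsilyl)oxy]-2,2,5a,7-tetramethyldecahydro-1-benzoxepin-6-yl]ethyl}-1-hydroxy-1,4,4,6-tetramethyl-2,3,3a,4,8,8a-hexahydroazulen-7(1H)-one
Product: 30 (1R,3aR,7S,8aR)-5-{2-[(3R,5aR,6R,7S,9aR)-3,7-bis[(tert-butyldimethylsilyl)oxy]-2,2,5a,7-tetramethyldecahydro-1-benzoxepin-6-yl]ethyl}-1,4,4,6-tetramethyl-1,2,3,3a,4,7,8,8a-octahydroazulene-1,7-diol
Conditions: (R)-2-methyl-CBS-oxazaborolidine (0.5 equiv), BH3·SMe2, THF, −30 °C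
Reagents that add atoms: none
Why: Corey–Bakshi–Shibata reduction: the (R)-oxazaborolidine delivers hydride 1,2 to the enone face that gives the 7S allylic alcohol, with the α-methyl alkenyl group acting as the large substituent (reagent control), and the free tertiary hydroxyl only consumes one equivalent of borane.

Step 18
Reactants: 30 (1R,3aR,7S,8aR)-5-{2-[(3R,5aR,6R,7S,9aR)-3,7-bis[(tert-butyldimethylsilyl)oxy]-2,2,5a,7-tetramethyldecahydro-1-benzoxepin-6-yl]ethyl}-1,4,4,6-tetramethyl-1,2,3,3a,4,7,8,8a-octahydroazulene-1,7-diol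
Product: 31 (3R,5aR,6R,7S,9aR)-6-{2-[(1R,3aR,7S,8aR)-1,7-dihydroxy-1,4,4,6-tetramethyl-1,2,3,3a,4,7,8,8a-octahydroazulen-5-yl]ethyl}-2,2,5a,7-tetramethyldecahydro-1-benzoxepine-3,7-diol
Conditions: HF·pyridine, pyridine, THF, 0 °C to rt
Reagents that add atoms: none
Why: Fluoride-mediated cleavage of both TBS ethers (desilylation) under pyridine-buffered conditions that should not ionize the allylic alcohol gives the pentaol.

**Compound list**
1 | dimethyl (2-oxopropyl)phosphonate | CC(=O)CP(=O)(OC)OC | starting material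
2 | geranyl bromide, (2E)-1-bromo-3,7-dimethylocta-2,6-diene | CC(C)=CCC/C(C)=C/CBr | starting material
3 | dimethyl [(5E)-6,10-dimethyl-2-oxoundeca-5,9-dien-1-yl]phosphonate | COP(=O)(OC)CC(=O)CC/C=C(\C)CCC=C(C)C | intermediate
4 | (benzyloxy)acetaldehyde | O=CCOCc1ccccc1 | starting material
5 | (2E,7E)-1-(benzyloxy)-8,12-dimethyltrideca-2,7,11-trien-4-one | O=C(/C=C/COCc1ccccc1)CC/C=C(\C)CCC=C(C)C | intermediate
6 | (4E)-6-(benzyloxy)-1-[(2R,3R)-3-{2-[(2R)-3,3-dimethyloxiran-2-yl]ethyl}-3-methyloxiran-2-yl]hex-4-en-3-one | O=C(/C=C/COCc1ccccc1)CC[C@H]1O[C@]1(C)CC[C@H]1OC1(C)C | intermediate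
7 | lithium (3Z)-6-(benzyloxy)-1-[(2R,3R)-3-{2-[(2R)-3,3-dimethyloxiran-2-yl]ethyl}-3-methyloxiran-2-yl]hex-3-en-3-olate (not isolated) | [Li]O/C(CC[C@H]1O[C@]1(C)CC[C@H]1OC1(C)C)=C\CCOCc1ccccc1 | intermediate
8 | {[(3Z)-6-(benzyloxy)-1-[(2R,3R)-3-{2-[(2R)-3,3-dimethyloxiran-2-yl]ethyl}-3-methyloxiran-2-yl]hex-3-en-3-yl]oxy}(tert-butyl)dimethylsilane | CC(C)(C)[Si](C)(C)O/C(CC[C@H]1O[C@]1(C)CC[C@H]1OC1(C)C)=C\CCOCc1ccccc1 | intermediate
9 | (3R,5aR,6R,9aR)-6-[2-(benzyloxy)ethyl]-3-[(tert-butyldimethylsilyl)oxy]-2,2,5a-trimethyloctahydro-1-benzoxepin-7(2H)-one | c1ccccc1COCC[C@@H]2[C@@]3(C)CC[C@@H](O[Si](C)(C)C(C)(C)C)C(C)(C)O[C@@H]3CCC2=O | intermediate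
10 | lithium (3R,5aR,6R,7S,9aR)-6-[2-(benzyloxy)ethyl]-3-[(tert-butyldimethylsilyl)oxy]-2,2,5a,7-tetramethyldecahydro-1-benzoxepin-7-olate (not isolated) | c1ccccc1COCC[C@@H]2[C@@]3(C)CC[C@@H](O[Si](C)(C)C(C)(C)C)C(C)(C)O[C@@H]3CC[C@]2(C)O[Li] | intermediate
11 | (3R,5aR,6R,7S,9aR)-6-[2-(benzyloxy)ethyl]-3,7-bis[(tert-butyldimethylsilyl)oxy]-2,2,5a,7-tetramethyldecahydro-1-benzoxepine | c1ccccc1COCC[C@@H]2[C@@]3(C)CC[C@@H](O[Si](C)(C)C(C)(C)C)C(C)(C)O[C@@H]3CC[C@]2(C)O[Si](C)(C)C(C)(C)C | intermediate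
12 | 2-[(3R,5aR,6R,7S,9aR)-3,7-bis[(tert-butyldimethylsilyl)oxy]-2,2,5a,7-tetramethyldecahydro-1-benzoxepin-6-yl]ethan-1-ol | OCC[C@@H]2[C@@]3(C)CC[C@@H](O[Si](C)(C)C(C)(C)C)C(C)(C)O[C@@H]3CC[C@]2(C)O[Si](C)(C)C(C)(C)C | intermediate
13 | (3R,5aR,6R,7S,9aR)-3,7-bis[(tert-butyldimethylsilyl)oxy]-6-(2-iodoethyl)-2,2,5a,7-tetramethyldecahydro-1-benzoxepine | ICC[C@@H]2[C@@]3(C)CC[C@@H](O[Si](C)(C)C(C)(C)C)C(C)(C)O[C@@H]3CC[C@]2(C)O[Si](C)(C)C(C)(C)C | intermediate
14 | cycloheptane-1,3-dione | O=C1CCCCC(=O)C1 | starting material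
15 | 2-methylcycloheptane-1,3-dione | CC1C(=O)CCCCC1=O | intermediate
16 | 3-ethoxy-2-methylcyclohept-2-en-1-one | CCOC1=C(C)C(=O)CCCC1 | intermediate
17 | 1-ethoxy-2-methyl-3-[(trimethylsilyl)oxy]cyclohepta-1,3-diene (not isolated) | CCOC1=C(C)C(O[Si](C)(C)C)=CCCC1 | intermediate
18 | 3-ethoxy-2-methylcyclohepta-2,6-dien-1-one | CCOC1=C(C)C(=O)C=CCC1 | intermediate
19 | 2-(2-bromoethyl)-2-methyl-1,3-dioxolane | CC1(CCBr)OCCO1 | starting material
20 | [2-(2-methyl-1,3-dioxolan-2-yl)ethyl]magnesium bromide (not isolated) | CC1(CC[Mg]Br)OCCO1 | intermediate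
21 | bromomagnesium enolate of (6S)-3-ethoxy-2-methyl-6-[2-(2-methyl-1,3-dioxolan-2-yl)ethyl]cyclohept-2-en-1-one (not isolated) | CCOC1=C(C)C(O[Mg]Br)=C[C@H](CCC2(C)OCCO2)CC1 | intermediate
22 | (6S)-3-ethoxy-2,7-dimethyl-6-[2-(2-methyl-1,3-dioxolan-2-yl)ethyl]cyclohept-2-en-1-one (C7 epimers) | CCOC1=C(C)C(=O)C(C)[C@H](CCC2(C)OCCO2)CC1 | intermediate
23 | (6S)-3-ethoxy-2,7,7-trimethyl-6-[2-(2-methyl-1,3-dioxolan-2-yl)ethyl]cyclohept-2-en-1-one | CCOC1=C(C)C(=O)C(C)(C)[C@H](CCC2(C)OCCO2)CC1 | intermediate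
24 | {[(6R)-3-ethoxy-2,7,7-trimethyl-6-[2-(2-methyl-1,3-dioxolan-2-yl)ethyl]cyclohepta-1,3-dien-1-yl]oxy}trimethylsilane (not isolated) | CCOC1=CC[C@@H](CCC2(C)OCCO2)C(C)(C)C(O[Si](C)(C)C)=C1C | intermediate
25 | (6R)-3-ethoxy-2,7,7-trimethyl-6-[2-(2-methyl-1,3-dioxolan-2-yl)ethyl]cyclohepta-2,4-dien-1-one | CCOC1=C(C)C(=O)C(C)(C)[C@H](CCC2(C)OCCO2)C=C1 | intermediate
26 | {2-[(3R,5aR,6R,7S,9aR)-3,7-bis[(tert-butyldimethylsilyl)oxy]-2,2,5a,7-tetramethyldecahydro-1-benzoxepin-6-yl]ethyl}lithium (not isolated) | [Li]CC[C@@H]2[C@@]3(C)CC[C@@H](O[Si](C)(C)C(C)(C)C)C(C)(C)O[C@@H]3CC[C@]2(C)O[Si](C)(C)C(C)(C)C | intermediate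
27 | lithium alkoxide of the 1,2-adduct of 26 to the carbonyl of 25 (tertiary dienyl carbinol, C1 epimers, not isolated) | CC1=C(OCC)C=C[C@@H](CCC4(C)OCCO4)C(C)(C)C1(O[Li])CC[C@@H]2[C@@]3(C)CC[C@@H](O[Si](C)(C)C(C)(C)C)C(C)(C)O[C@@H]3CC[C@]2(C)O[Si](C)(C)C(C)(C)C | intermediate
28 | (5R)-3-{2-[(3R,5aR,6R,7S,9aR)-3,7-bis[(tert-butyldimethylsilyl)oxy]-2,2,5a,7-tetramethyldecahydro-1-benzoxepin-6-yl]ethyl}-2,4,4-trimethyl-5-(3-oxobutyl)cyclohepta-2,6-dien-1-one | CC1=C(CC[C@@H]2[C@@]3(C)CC[C@@H](O[Si](C)(C)C(C)(C)C)C(C)(C)O[C@@H]3CC[C@]2(C)O[Si](C)(C)C(C)(C)C)C(C)(C)[C@H](CCC(C)=O)C=CC1=O | intermediate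
29 | (1R,3aR,8aR)-5-{2-[(3R,5aR,6R,7S,9aR)-3,7-bis[(tert-butyldimethylsilyl)oxy]-2,2,5a,7-tetramethyldecahydro-1-benzoxepin-6-yl]ethyl}-1-hydroxy-1,4,4,6-tetramethyl-2,3,3a,4,8,8a-hexahydroazulen-7(1H)-one | CC1=C(CC[C@@H]2[C@@]3(C)CC[C@@H](O[Si](C)(C)C(C)(C)C)C(C)(C)O[C@@H]3CC[C@]2(C)O[Si](C)(C)C(C)(C)C)C(C)(C)[C@@H]2CC[C@@](C)(O)[C@@H]2CC1=O | intermediate
30 | (1R,3aR,7S,8aR)-5-{2-[(3R,5aR,6R,7S,9aR)-3,7-bis[(tert-butyldimethylsilyl)oxy]-2,2,5a,7-tetramethyldecahydro-1-benzoxepin-6-yl]ethyl}-1,4,4,6-tetramethyl-1,2,3,3a,4,7,8,8a-octahydroazulene-1,7-diol | CC1=C(CC[C@@H]2[C@@]3(C)CC[C@@H](O[Si](C)(C)C(C)(C)C)C(C)(C)O[C@@H]3CC[C@]2(C)O[Si](C)(C)C(C)(C)C)C(C)(C)[C@@H]2CC[C@@](C)(O)[C@@H]2C[C@@H]1O | intermediate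
31 | (3R,5aR,6R,7S,9aR)-6-{2-[(1R,3aR,7S,8aR)-1,7-dihydroxy-1,4,4,6-tetramethyl-1,2,3,3a,4,7,8,8a-octahydroazulen-5-yl]ethyl}-2,2,5a,7-tetramethyldecahydro-1-benzoxepine-3,7-diol | CC1=C(CC[C@@H]2[C@@]3(C)CC[C@@H](O)C(C)(C)O[C@@H]3CC[C@]2(C)O)C(C)(C)[C@@H]2CC[C@@](C)(O)[C@@H]2C[C@@H]1O | target

Total step count: 18. Longest linear sequence: 12 steps (steps 1–8, then 15–18); the second branch (steps 9–14) joins at step 15.

**Steps most likely to fail**

Step 5 (cascade). The epoxonium ion may be captured by an oxygen nucleophile or lose a proton before the enol silane closes the carbocycle, or the carbocycle may close through a boat and erode the C5a/C6 relationship. The fallback sets out from 6 and comes back at 9. Conjugate reduction of 6 with L-Selectride and trapping of the enolate with PhNTf2 would give the (Z)-enol triflate F1. Pd-catalysed Kumada coupling with Me3SiCH2MgCl would give the allylsilane F2, a more nucleophilic terminator that ends the cascade irreversibly by loss of silicon. MeAlCl2 in CH2Cl2 at −78 °C would then give the exocyclic-methylene alcohol F3, which is silylated (TBSOTf, 2,6-lutidine) to the silyl ether F4 and ozonized (O3; Me2S) to ketone 9.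

Step 12 (conjugate addition). Facial discrimination may be low or addition slow because the enone arm is deactivated by cross-conjugation with the vinylogous ester; the Grignard reagent may add 1,2; C-methylation of the magnesium enolate may be incomplete. The fallback sets out from 18 and comes back at 22. Rhodium-catalysed asymmetric 1,4-addition (Hayashi–Miyaura; [Rh(cod)Cl]2, BINAP, aq. KOH, dioxane) of the alkenylboronate F5 (from hydroboration of 2-ethynyl-2-methyl-1,3-dioxolane with pinacolborane) to 18 would give the 6-alkenyl enone F6. Hydrogenation of its disubstituted alkene (H2, Pd/C) would give the saturated vinylogous ester F7, and LDA/MeI would methylate it at C7 to give 22.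

Step 16 (key step). Simple reduction or reductive dimerization of the dienone may outrun ring closure, the product enone may be over-reduced, or samarium chelation may erode facial control at the carbinol carbon. The fallback sets out from 28 and comes back at 31. Kinetic enolization of the methyl ketone of 28 (LDA, TESCl, −78 °C) would give the 2-silyloxy alkene F8. Iron-hydride hydrogen-atom transfer (Fe(acac)3, PhSiH3, EtOH/ethylene glycol) would generate the tertiary α-silyloxy radical, which closes 5-exo on the enone (MHAT-initiated radical conjugate addition) to give the silyl ether F9. CBS reduction as in step 17 would give the allylic alcohol F10, and HF·pyridine would remove all three silyl groups to give 31.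

**Further compounds**
F1 | step 5 | (3Z)-6-(benzyloxy)-1-[(2R,3R)-3-{2-[(2R)-3,3-dimethyloxiran-2-yl]ethyl}-3-methyloxiran-2-yl]hex-3-en-3-yl trifluoromethanesulfonate | O=S(=O)(O/C(CC[C@H]1O[C@]1(C)CC[C@H]1OC1(C)C)=C\CCOCc1ccccc1)C(F)(F)F
F2 | step 5 | {(2Z)-5-(benzyloxy)-2-[2-((2R,3R)-3-{2-[(2R)-3,3-dimethyloxiran-2-yl]ethyl}-3-methyloxiran-2-yl)ethyl]pent-2-en-1-yl}trimethylsilane | C[Si](C)(C)C/C(CC[C@H]1O[C@]1(C)CC[C@H]1OC1(C)C)=C\CCOCc1ccccc1
F3 | step 5 | (3R,5aR,6S,9aR)-6-[2-(benzyloxy)ethyl]-2,2,5a-trimethyl-7-methylidenedecahydro-1-benzoxepin-3-ol | c1ccccc1COCC[C@@H]2[C@@]3(C)CC[C@@H](O)C(C)(C)O[C@@H]3CCC2=C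
F4 | step 5 | {[(3R,5aR,6S,9aR)-6-[2-(benzyloxy)ethyl]-2,2,5a-trimethyl-7-methylidenedecahydro-1-benzoxepin-3-yl]oxy}(tert-butyl)dimethylsilane | c1ccccc1COCC[C@@H]2[C@@]3(C)CC[C@@H](O[Si](C)(C)C(C)(C)C)C(C)(C)O[C@@H]3CCC2=C
F5 | step 12 | 4,4,5,5-tetramethyl-2-[(E)-2-(2-methyl-1,3-dioxolan-2-yl)ethenyl]-1,3,2-dioxaborolane | CC1(/C=C/B2OC(C)(C)C(C)(C)O2)OCCO1
F6 | step 12 | (6R)-3-ethoxy-2-methyl-6-[(E)-2-(2-methyl-1,3-dioxolan-2-yl)ethenyl]cyclohept-2-en-1-one | CCOC1=C(C)C(=O)C[C@H](/C=C/C2(C)OCCO2)CC1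
F7 | step 12 | (6S)-3-ethoxy-2-methyl-6-[2-(2-methyl-1,3-dioxolan-2-yl)ethyl]cyclohept-2-en-1-one | CCOC1=C(C)C(=O)C[C@H](CCC2(C)OCCO2)CC1
F8 | step 16 | (5R)-3-{2-[(3R,5aR,6R,7S,9aR)-3,7-bis[(tert-butyldimethylsilyl)oxy]-2,2,5a,7-tetramethyldecahydro-1-benzoxepin-6-yl]ethyl}-2,4,4-trimethyl-5-{3-[(triethylsilyl)oxy]but-3-en-1-yl}cyclohepta-2,6-dien-1-one | CC1=C(CC[C@@H]2[C@@]3(C)CC[C@@H](O[Si](C)(C)C(C)(C)C)C(C)(C)O[C@@H]3CC[C@]2(C)O[Si](C)(C)C(C)(C)C)C(C)(C)[C@H](CCC(=C)O[Si](CC)(CC)CC)C=CC1=O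
F9 | step 16 | (1R,3aR,8aR)-5-{2-[(3R,5aR,6R,7S,9aR)-3,7-bis[(tert-butyldimethylsilyl)oxy]-2,2,5a,7-tetramethyldecahydro-1-benzoxepin-6-yl]ethyl}-1,4,4,6-tetramethyl-1-[(triethylsilyl)oxy]-2,3,3a,4,8,8a-hexahydroazulen-7(1H)-one | CC1=C(CC[C@@H]2[C@@]3(C)CC[C@@H](O[Si](C)(C)C(C)(C)C)C(C)(C)O[C@@H]3CC[C@]2(C)O[Si](C)(C)C(C)(C)C)C(C)(C)[C@@H]2CC[C@@](C)(O[Si](CC)(CC)CC)[C@@H]2CC1=O
F10 | step 16 | (1R,3aR,7S,8aR)-5-{2-[(3R,5aR,6R,7S,9aR)-3,7-bis[(tert-butyldimethylsilyl)oxy]-2,2,5a,7-tetramethyldecahydro-1-benzoxepin-6-yl]ethyl}-1,4,4,6-tetramethyl-1-[(triethylsilyl)oxy]-1,2,3,3a,4,7,8,8a-octahydroazulen-7-ol | CC1=C(CC[C@@H]2[C@@]3(C)CC[C@@H](O[Si](C)(C)C(C)(C)C)C(C)(C)O[C@@H]3CC[C@]2(C)O[Si](C)(C)C(C)(C)C)C(C)(C)[C@@H]2CC[C@@](C)(O[Si](CC)(CC)CC)[C@@H]2C[C@@H]1O
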